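Its constants were drawn at random within sensible limits.

The constants give one rate worth carrying through this flask, and these are the equations and settings it comes from.

    reagent in the reaction phase ⇌ reagent in the second phase, rate k1*([reagent in the reaction phase] - [reagent in the second phase]/K1) per volume of the first phase (K1 = 0.44, k1 = 0.079 s⁻¹)
    substrate + reagent in the reaction phase → target (k2 = 0.068 L mol⁻¹ s⁻¹)
    crystals ⇌ target, rate k3*(cs3 - [target]) while solid is left; crystals form when [target] > cs3 (cs3 = 9.1 mM, k3 = 0.51 s⁻¹)
    reagent in the reaction phase + target → over-reaction product (k4 = 0.041 L mol⁻¹ s⁻¹)
    substrate + target → side product (k5 = 0.17 L mol⁻¹ s⁻¹)

substrate 0.30 M; reagent in the second phase 1.50 equiv; time 2.0 min; volume of the second phase over the first 0.25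

- percent here means substrate units held: one side product counts as two
- what is said of target includes crystals
- in the second phase: reagent in the second phase; everything else is in the first
- charges count per volume of the first phase; a concentration in a rate is the amount of a species over the volume of its own phase; every rate counts per litre of the first phase
- crystals is a solid; its amount is given per volume of the solution
- run time (flask): 2.0 min

- amount of target and crystals together at 2.0 min, in percent of the substrate charged
- the change that raises the amount of target and crystals together at 2.0 min, in percent of the substrate charged most ("none" if none brings more than 2 percentage points) (Sunday's / Wednesday's / Friday's / Tuesday's / none)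
- amount of target and crystals together at 2.0 min, in percent of the substrate charged, after Tuesday's

- Sunday's: doubling the dissolution coefficient of step 3, all else as stated
- Wednesday's: doubling the solubility in step 3, all else as stated
- Friday's: doubling the transfer coefficient of step 1, all else as stated
- Tuesday's: doubling the amount of reagent in the second phase, all else as stated

Let a be the substrate left, as a fraction of its charge, and let x be the reagent's excess over the substrate, 0.500 of that charge. The substrate is therefore the limiting reagent.

1. Transfer between the phases relaxes in 1.25 s, far shorter than the run. We therefore keep the unspent reagent at its partition, with 90.1% of it in the reaction phase.

2. We count the step to target by itself, with one reagent per substrate, so the unspent reagent is a + x. Then a falls at g·a·(a + x), where g, 1.10 min⁻¹, is the flask's clock: the rate constant of that step, times the substrate charge, times the share in the reaction phase.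

3. The first way replaces the reagent curve by a straight line. With a nil at the end, the mean is 1.00 and a = exp(−g·mean·t) gives 11.0%. Putting that back raises the mean to 1.06 and gives 9.76%.

4. The second way integrates exactly. The ratio (a + x)/a starts at 1.50 and grows by the factor 3.01, so a is x over their product less 1, which gives 14.2%.

5. The two ways part, so we test the line. Halfway through the run the exact law leaves 0.812 of reagent unspent, less than the line's 1.06. The curve sags below the line, so the mean cheats: it counts too much reagent and too little substrate. We keep 14.2%. Our reckoning stops here: it does not divide the spent substrate among target and the two losses.

6. The forecast gives 64% for target and crystals together, Tuesday's as the best change, and 71% after Tuesday's, holding that “Doubling the reagent pushes conversion to essentially complete, which outweighs the extra over-reaction”. It puts the substrate at about 90% converted, where our reckoning gives 85.8%.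

The simulation gives 64.5% for target and crystals together, with Tuesday's best at a gain of 9.4 percentage points, reaching 73.9%, and the forecast stands. At 2.00 min the flask holds 11.2% substrate, 19.4% side product and 4.92% over-reaction product beside its target. The clock reckons 14.2% of the substrate left in this flask, against the 11.2% found. For the same flask read at 30 s, the clock reckons 51.2% of the substrate left, and that flask holds 49%.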